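It is easy to judge the added ligand by its charge, but you should judge it by what stays spare once the catalyst has taken its share.

the same everywhere: left-handed substrate 0.031 M; right-handed substrate 0.031 M; gas 4.7 mM (held)
- blue: free catalyst 1.2 mol%; added ligand 1.5 mM; run made earlier
- amber: free catalyst 1.2 mol%; added ligand 2.4 mM; run made earlier
- teal: free catalyst 2.4 mol%; added ligand 1.1 mM; run made earlier
- flask: free catalyst 1.2 mol%; added ligand 1.1 mM; time 8.0 h

| run | time / h | right-handed substrate / % | left-handed substrate / % | left-handed product / % |
|---|---|---|---|---|
| blue | 0.500 | 48 | 46 | 3 |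
| blue | 1.00 | 48 | 43 | 7 |
| blue | 2.00 | 50 | 36 | 15 |
| blue | 3.00 | 49 | 32 | 17 |
| blue | 6.00 | 49 | 18 | 31 |
| amber | 0.500 | 51 | 47 | 4 |
| amber | 1.00 | 49 | 45 | 3 |
| amber | 2.00 | 49 | 40 | 11 |
| amber | 3.00 | 50 | 39 | 9 |
| amber | 6.00 | 50 | 30 | 20 |
| teal | 1.33 | 45 | 22 | 31 |
| teal | 2.50 | 46 | 8 | 40 |
| teal | 4.00 | 43 | 5 | 48 |
| teal | 5.00 | 42 | 0 | 50 |
| teal | 6.00 | 39 | 1 | 49 |

(scatter of a reading: 1.5 percentage points)

- free catalyst is single-handed; left-handed substrate and right-handed substrate are mirror images of each other, charged as a racemate, each of them at the stated concentration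
- at the start none of the gas is in solution

1. whether the excess of right-handed substrate over left-handed substrate among what is left of the two reaches 90% by 8.0 h (yes / no)
2. the highest excess of right-handed substrate over left-handed substrate among what is left of the two up to 8.0 h

Let r be right-handed over left-handed substrate, so the excess is (r − 1)/(r + 1). Let τ, the clearing time, be the time in which r grows by a factor e, taken as steady, so that ln r = t/τ. The excess wanted needs t/τ = 2.94, so two times matter: τ and the 8.0 h allowed.

The catalyst, 0.372 mM in this flask, is less than the ligand, so I treat it as the limiting reagent of their binding, one ligand each. Call q the spare ligand per catalyst. The amber run has q = 5.45 and reads τ = 11.7 h; the teal run has q = 0.478 and reads τ = 1.86 h. A straight line between them, at this flask's q = 1.96, gives a clearing time of 4.80 h. The blue run warns of the doubt: its last reading gives 5.99 h, the line 6.94 h. So t/τ reaches 1.67, less than needed, and my top is 68.2%.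

The forecast answers no with a top of 72%, above my figure, holding that “Added ligand clearly inhibits”.

The flask gives no, with a top of 66.8%.

    free catalyst + left-handed substrate ⇌ catalyst intermediate A (K = 820 /M, k = 7.50 /M/s)
    coupling partner + catalyst intermediate A → free catalyst + left-handed product (k = 26.0 /M/s)
    coupling partner ⇌ dormant form (K = 5.20, k = 0.00140 /s)
    gas ⇌ coupling partner, rate k4*(csat - [coupling partner]) (kL = 0.0310 /s)
    free catalyst + right-handed substrate ⇌ catalyst intermediate B (K = 66.0 /M, k = 14.0 /M/s)
    coupling partner + catalyst intermediate B → free catalyst + right-handed product (k = 1.50 /M/s)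
    free catalyst + added ligand ⇌ idle complex, settled at all times (K = 52000 /M)

The flask's substrates at 8.00 h put τ at 4.95 h, beside my 4.80 h. The main reason right-handed substrate stays ahead in this flask is the back reaction of catalyst intermediate B to free catalyst + right-handed substrate: in the run of this flask with that way back taken away, the excess at 8.00 h is −47.0%, not 66.8%.

With 0.72 mol% of free catalyst, the line gives τ = 8.72 h, hence a top of 42.9%. That flask computes to 39.2%.

All runs are simulated with made-up constants.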